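A direct plan would take the intact flavone luteolin A1, let sulfuryl fluoride fluorosulfate O-7 and close the catechol to give luteolin 3',4'-cyclic sulfate 7-fluorosulfate A2, open the cyclic sulfate of A2 with methoxide so that the methyl group ended on O-4' and the sulfate stayed on O-3', giving sodium diosmetin 7-fluorosulfate 3'-sulfate A3, and finally hydrolyse the S–F group of A3 at O-7. Its weakest steps would be:
- the ring opening with methyl transfer, which is unprecedented and would have to tell O-3' from O-4';
- the fluorosulfation, in which a metered gas would have to hit O-7 and the catechol yet spare the 5-OH;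
- the unmasking of the fluorosulfate, which would pass through an alkylating methyl sulfate diester beside a free 5-OH.

Strategy. The flavone is cut through ring C at both of its bonds to ring A, C4a–C4 and C8a–O1: ring A enters as 3,5-bis(benzyloxy)benzyne, ring B with C2, C3 and C4 as an arylpropiolic acid made from O-benzylisovanillin. In one operation the aryne inserts into the C–O bond of the acid and the resulting o-hydroxyaryl ynone closes ring C; the oxygen at C5, which flanks the triple bond of the aryne, steers the carbonyl to C4a. The 4'-methyl ether is bought with isovanillin, so no catechol has to be differentiated, and sulfur enters last, as SO3, on the only two hydroxyls that are not chelated, so no cyclic sulfate is opened and no fluorosulfate is unmasked.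

Key step: step 5

Assumption: the target is wanted as the free bis(hydrogen sulfate) of the SMILES, a strong acid that is set free from its salt only in the last operation and kept cold; 1 and 6 are taken as catalogue compounds.

Step 1
Reactants: 1 3,5-bis(benzyloxy)phenol
Product: 2 2-bromo-3,5-bis(benzyloxy)phenol
Conditions: NBS (1.0 equiv, in portions), i-Pr2NH (10 mol %), CH2Cl2, −78 to −40 °C, dark
Reagents that add atoms: N-bromosuccinimide, O=C1CCC(=O)N1Br
Why: Amine-catalysed electrophilic bromination, in which the N-bromoamine is held by a hydrogen bond to the phenol OH and delivers bromine to the ortho carbon; C2 and C6 are equivalent by symmetry, so only C4, which is crowded by two benzyloxy groups, competes.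

Step 2
Reactants: 2 2-bromo-3,5-bis(benzyloxy)phenol
Product: 5 3,5-bis(benzyloxy)-2-(trimethylsilyl)phenyl trifluoromethanesulfonate, via trimethylsilyl ether 3 (not isolated), via lithium phenoxide 4 (not isolated)
Conditions: HMDS (0.8 equiv), THF, 65 °C, then evaporate; n-BuLi (1.1 equiv), THF, −100 °C, 20 min; Tf2O (1.2 equiv), −100 °C to rt
Reagents that add atoms: hexamethyldisilazane, C[Si](C)(C)N[Si](C)(C)C; trifluoromethanesulfonic anhydride, O=S(=O)(OS(=O)(=O)C(F)(F)F)C(F)(F)F
Why: O-silylation, bromine–lithium exchange, anionic 1,3 O→C silyl shift (retro-Brook rearrangement) to phenoxide 4 and O-triflation form the standard entry to an ortho-silylaryl triflate (Kobayashi aryne precursor), the exchange at −100 °C being far faster than any attack of n-BuLi on the benzyl ethers.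

Step 3
Reactants: 6 3-(benzyloxy)-4-methoxybenzaldehyde (O-benzylisovanillin)
Product: 7 2-(benzyloxy)-4-(2,2-dibromoethenyl)-1-methoxybenzene
Conditions: CBr4 (2 equiv), PPh3 (4 equiv), CH2Cl2, 0 °C, 1 h
Reagents that add atoms: carbon tetrabromide, BrC(Br)(Br)Br
Why: First stage of the Corey–Fuchs sequence, a Wittig-type olefination of the aryl aldehyde by the ylide Ph3P=CBr2 formed from CBr4 and PPh3, to which aryl benzyl and methyl ethers are inert.

Step 4
Reactants: 7 2-(benzyloxy)-4-(2,2-dibromoethenyl)-1-methoxybenzene
Product: 10 3-[3-(benzyloxy)-4-methoxyphenyl]prop-2-ynoic acid, via lithium acetylide 8 (not isolated), via lithium propiolate 9 (not isolated)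
Conditions: n-BuLi (2.2 equiv), THF, −78 to 0 °C; dry CO2 (gas), −78 °C to rt; 1 M HCl
Reagents that add atoms: carbon dioxide, O=C=O
Why: Second stage of the Corey–Fuchs sequence, in which bromine–lithium exchange, α-elimination with 1,2-hydrogen shift (Fritsch–Buttenberg–Wiechell rearrangement) and deprotonation give acetylide 8, which is carboxylated by CO2 to 9 and protonated.

Step 5
Reactants: 5 3,5-bis(benzyloxy)-2-(trimethylsilyl)phenyl trifluoromethanesulfonate (1.5 equiv); 10 3-[3-(benzyloxy)-4-methoxyphenyl]prop-2-ynoic acid (1.0 equiv)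
Product: 14 5,7-bis(benzyloxy)-2-[3-(benzyloxy)-4-methoxyphenyl]-4H-chromen-4-one (tri-O-benzyldiosmetin), via aryne 11 (not isolated), via aryl ester carbanion 12 (not isolated), via ynone phenoxide 13 (not isolated)
Conditions: CsF (4 equiv), THF (0.1 M), 125 °C, sealed tube, 24 h
Reagents that add atoms: none
Why: Fluoride strips the trimethylsilyl group of 5 and triflate leaves, giving aryne 11, whose triple bond is distorted by the benzyloxy group at C3 so that the cesium carboxylate of 10 attacks C1 (the carbon remote from that group, the future C8a) and the negative charge develops at C2 (the future C4a), where the neighbouring C–O bond stabilises it inductively. Carbanion 12 then adds to its own ester carbonyl (4-exo-trig) and the four-membered adduct opens to the chelated phenoxide 13, a net 1,3 O→C acyl shift that amounts to insertion of the aryne into the C–O bond of the acid and forms the C4a–C4 and C8a–O1 bonds in the orientation that a 5-oxygenated flavone needs. The phenoxide of 13 closes ring C by 6-endo-dig oxa-Michael addition to the ynone, the mode that o-hydroxyaryl ynones follow in aprotic media, and the proton of the acid ends at C3. The closest known reaction type is the fluoride-induced intermolecular C–O addition of carboxylic acids to arynes, which gives o-hydroxyaryl ketones and, from 3-arylpropiolic acids, flavones, and which is related to aryne acyl-alkylation. The step needs regioselectivity in the aryne addition, secured by the benzyloxy group at C3 (the one at C5 is too remote to override it), and attack of the carbanion on the carbonyl and not on the alkyne, secured by the ester carbonyl lying two atoms from C2 while the linear C≡C unit holds the β-carbon away. No stereocenter is formed.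

Step 6
Reactants: 14 5,7-bis(benzyloxy)-2-[3-(benzyloxy)-4-methoxyphenyl]-4H-chromen-4-one
Product: 15 diosmetin (5,7,3'-trihydroxy-4'-methoxyflavone)
Conditions: H2 (1 atm), Pd/C (10 wt % Pd), THF/MeOH 1:1, rt, 6 h; filter through Celite
Reagents that add atoms: none
Why: Catalytic hydrogenolysis of the three aryl benzyl ethers over palladium, in which the C2–C3 double bond, a vinylogous ester, resists hydrogenation at 1 atm and the aryl methyl ether is untouched.

Step 7
Reactants: 15 diosmetin
Product: 17 luteolin 4'-methyl ether 7,3'-disulfate (target), via bis(triethylammonium) salt 16 (not isolated)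
Conditions: SO3·NEt3 (4 equiv), DMA, 55 °C, 4 h; precipitate with acetone/Et2O; C18 plug (H2O, then H2O/MeOH) to wash out triethylammonium sulfate, eluate taken on directly; strongly acidic cation-exchange resin (sulfonated polystyrene, H+ form), H2O, 0–5 °C; lyophilise
Reagents that add atoms: sulfur trioxide–triethylamine complex, CC[N+](CC)(CC)S(=O)(=O)[O-]
Why: O-Sulfation of phenols with a sulfur trioxide–amine complex takes the 7-OH and the 3'-OH, the only hydroxyls that are not tied up, whereas the 5-OH is locked in the hydrogen bond to the C4 carbonyl and should stay free, as is usual for 5-hydroxyflavones; the cold acidic resin then replaces triethylammonium by protons without hydrolysing the aryl sulfates.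

## Compound list
1 | 3,5-bis(benzyloxy)phenol | Oc1cc(OCc2ccccc2)cc(OCc2ccccc2)c1 | starting material
2 | 2-bromo-3,5-bis(benzyloxy)phenol | Oc1cc(OCc2ccccc2)cc(OCc2ccccc2)c1Br | intermediate
3 | [2-bromo-3,5-bis(benzyloxy)phenoxy]trimethylsilane | C[Si](C)(C)Oc1cc(OCc2ccccc2)cc(OCc2ccccc2)c1Br | intermediate
4 | lithium 3,5-bis(benzyloxy)-2-(trimethylsilyl)phenoxide | [Li+].[O-]c1cc(OCc2ccccc2)cc(OCc2ccccc2)c1[Si](C)(C)C | intermediate
5 | 3,5-bis(benzyloxy)-2-(trimethylsilyl)phenyl trifluoromethanesulfonate | C[Si](C)(C)c1c(OS(=O)(=O)C(F)(F)F)cc(OCc2ccccc2)cc1OCc1ccccc1 | intermediate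
6 | 3-(benzyloxy)-4-methoxybenzaldehyde (O-benzylisovanillin) | COc1ccc(C=O)cc1OCc1ccccc1 | starting material
7 | 2-(benzyloxy)-4-(2,2-dibromoethenyl)-1-methoxybenzene | COc1ccc(C=C(Br)Br)cc1OCc1ccccc1 | intermediate
8 | lithium [3-(benzyloxy)-4-methoxyphenyl]acetylide | [Li+].[C-]#Cc1ccc(OC)c(OCc2ccccc2)c1 | intermediate
9 | lithium 3-[3-(benzyloxy)-4-methoxyphenyl]prop-2-ynoate | [Li+].[O-]C(=O)C#Cc1ccc(OC)c(OCc2ccccc2)c1 | intermediate
10 | 3-[3-(benzyloxy)-4-methoxyphenyl]prop-2-ynoic acid | OC(=O)C#Cc1ccc(OC)c(OCc2ccccc2)c1 | intermediate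
11 | 3,5-bis(benzyloxy)benzyne (1,2-didehydro-3,5-bis(benzyloxy)benzene) | C1#CC(OCc2ccccc2)=CC(OCc2ccccc2)=C1 | intermediate
12 | cesium 2,4-bis(benzyloxy)-6-{3-[3-(benzyloxy)-4-methoxyphenyl]prop-2-ynoyloxy}benzen-1-ide (aryl ester carbanion) | [Cs+].O=C(C#Cc1ccc(OC)c(OCc2ccccc2)c1)Oc1cc(OCc2ccccc2)cc(OCc2ccccc2)[c-]1 | intermediate
13 | cesium 3,5-bis(benzyloxy)-2-{3-[3-(benzyloxy)-4-methoxyphenyl]prop-2-ynoyl}phenoxide | [Cs+].[O-]c1cc(OCc2ccccc2)cc(OCc2ccccc2)c1C(=O)C#Cc1ccc(OC)c(OCc2ccccc2)c1 | intermediate
14 | 5,7-bis(benzyloxy)-2-[3-(benzyloxy)-4-methoxyphenyl]-4H-chromen-4-one | COc1ccc(-c2cc(=O)c3c(OCc4ccccc4)cc(OCc4ccccc4)cc3o2)cc1OCc1ccccc1 | intermediate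
15 | diosmetin (5,7-dihydroxy-2-(3-hydroxy-4-methoxyphenyl)-4H-chromen-4-one) | COc1ccc(-c2cc(=O)c3c(O)cc(O)cc3o2)cc1O | intermediate
16 | bis(triethylammonium) diosmetin 7,3'-disulfate | COc1ccc(-c2cc(=O)c3c(O)cc(OS(=O)(=O)[O-])cc3o2)cc1OS(=O)(=O)[O-].CC[NH+](CC)CC.CC[NH+](CC)CC | intermediate
17 | luteolin 4'-methyl ether 7,3'-disulfate (diosmetin 7,3'-bis(hydrogen sulfate)), achiral | COc1ccc(-c2cc(=O)c3c(O)cc(OS(=O)(=O)O)cc3o2)cc1OS(=O)(=O)O | target

Total step count: 7. Longest linear sequence: 5 steps (1 → 2 → 5 → 14 → 15 → 17, or 6 → 7 → 10 → 14 → 15 → 17).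

Steps most likely to fail

1. Step 5 (aryne insertion and closure of ring C). What may go wrong:
   - the carbanion may be protonated before the acyl group migrates, which would stop at the aryl ester;
   - the carbanion may add to the alkyne in conjugate fashion;
   - the propiolate may lose CO2 at 125 °C;
   - the aryne may be consumed by the product phenoxide.

   The fallback is a carbonylative Sonogashira annulation and sets out from 1 and 7. Compound 1 would be iodinated ortho to the hydroxyl with NIS and catalytic i-Pr2NH in CH2Cl2 at −78 °C to give 3,5-bis(benzyloxy)-2-iodophenol F1. Compound 7 would be treated with n-BuLi (2.2 equiv, THF, −78 °C) and then aqueous NH4Cl to give 2-(benzyloxy)-4-ethynyl-1-methoxybenzene F2. Coupling of F1 and F2 under CO (1 atm) with PdCl2(PPh3)2 in Et2NH at 40–60 °C would give 1-[2,4-bis(benzyloxy)-6-hydroxyphenyl]-3-[3-(benzyloxy)-4-methoxyphenyl]prop-2-yn-1-one F3. In the amine medium F3 cyclises through its β-aminoenone in the 6-endo sense, and the route is rejoined at 14.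

2. Step 7 (disulfation and release of the free acid). What may go wrong:
   - sulfation of the acidic 7-OH may be incomplete, or the 5-OH may be sulfated as well, and the anionic mixture is hard to separate;
   - the aryl sulfates may be hydrolysed under acid catalysis during proton exchange and drying.

   The fallback uses masked sulfate diesters and sets out from 15. Treatment with 2,2,2-trichloroethyl chlorosulfate, Et3N and DMAP in THF at 0 °C would give the neutral diosmetin 7,3'-bis(2,2,2-trichloroethyl sulfate) F4, which can be purified on silica. Reductive removal of the trichloroethyl groups with Zn dust and HCO2NH4 in MeOH at rt would give diammonium diosmetin 7,3'-disulfate F5. The same cold proton exchange as in step 7 leads from F5 to 17.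

3. Step 1 (ortho-bromination). What may go wrong:
   - bromination may occur para to the hydroxyl, or twice, on this very electron-rich ring, giving mixtures that are hard to separate.

   The fallback is a carbamate-directed ortho-metalation that sets out from 1 and bypasses steps 1 and 2. Compound 1 would be converted with i-PrNCO and catalytic Et3N in CH2Cl2 into 3,5-bis(benzyloxy)phenyl N-isopropylcarbamate F6. N-Silylation of F6 in the flask with TBSOTf and TMEDA in Et2O, ortho-lithiation between the carbamate and a benzyloxy group with n-BuLi and TMEDA at −78 °C, and a TMSCl quench would give 3,5-bis(benzyloxy)-2-(trimethylsilyl)phenyl N-isopropylcarbamate F7 after work-up. Cleavage of the carbamate with DBU and Et2NH in MeCN at 40 °C would release 3,5-bis(benzyloxy)-2-(trimethylsilyl)phenol F8. Triflation of F8 in the same flask with PhNTf2 rejoins the route at 5.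

Further compounds
F1 | step 5 | 3,5-bis(benzyloxy)-2-iodophenol | Oc1cc(OCc2ccccc2)cc(OCc2ccccc2)c1I
F2 | step 5 | 2-(benzyloxy)-4-ethynyl-1-methoxybenzene | C#Cc1ccc(OC)c(OCc2ccccc2)c1
F3 | step 5 | 1-[2,4-bis(benzyloxy)-6-hydroxyphenyl]-3-[3-(benzyloxy)-4-methoxyphenyl]prop-2-yn-1-one | Oc1cc(OCc2ccccc2)cc(OCc2ccccc2)c1C(=O)C#Cc1ccc(OC)c(OCc2ccccc2)c1
F4 | step 7 | diosmetin 7,3'-bis(2,2,2-trichloroethyl sulfate) | COc1ccc(-c2cc(=O)c3c(O)cc(OS(=O)(=O)OCC(Cl)(Cl)Cl)cc3o2)cc1OS(=O)(=O)OCC(Cl)(Cl)Cl
F5 | step 7 | diammonium diosmetin 7,3'-disulfate | COc1ccc(-c2cc(=O)c3c(O)cc(OS(=O)(=O)[O-])cc3o2)cc1OS(=O)(=O)[O-].[NH4+].[NH4+]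
F6 | step 1 | 3,5-bis(benzyloxy)phenyl N-isopropylcarbamate | CC(C)NC(=O)Oc1cc(OCc2ccccc2)cc(OCc2ccccc2)c1
F7 | step 1 | 3,5-bis(benzyloxy)-2-(trimethylsilyl)phenyl N-isopropylcarbamate | CC(C)NC(=O)Oc1cc(OCc2ccccc2)cc(OCc2ccccc2)c1[Si](C)(C)C
F8 | step 1 | 3,5-bis(benzyloxy)-2-(trimethylsilyl)phenol | Oc1cc(OCc2ccccc2)cc(OCc2ccccc2)c1[Si](C)(C)C
A1 | direct plan | luteolin (5,7,3',4'-tetrahydroxyflavone) | O=c1cc(-c2ccc(O)c(O)c2)oc2cc(O)cc(O)c12
A2 | direct plan | luteolin 3',4'-cyclic sulfate 7-fluorosulfate | O=c1cc(-c2ccc3c(c2)OS(=O)(=O)O3)oc2cc(OS(=O)(=O)F)cc(O)c12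
A3 | direct plan | sodium diosmetin 7-fluorosulfate 3'-sulfate | COc1ccc(-c2cc(=O)c3c(O)cc(OS(=O)(=O)F)cc3o2)cc1OS(=O)(=O)[O-].[Na+]
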